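(The data were computed with constants of no real substance; the scatter is artificial.)

Count the reagent first.

- green: solid substrate 1.5 M; reagent 0.53 equiv; protic impurity 0.15 M; run made earlier
- flask: solid substrate 1.5 M; reagent 1.05 equiv; protic impurity 0.150 M; time 2.5 d

- green (time / d: target / %, solid substrate / %): 0.625: 7.5, 68.6; 0.833: 11.0, 61.8; 1.04: 15.3, 55.6; 1.25: 18.3, 50.5; 1.67: 23.9, 40.8; 2.08: 28.3, 31.6; 2.50: 31.9, 24.4

(scatter of a reading: 0.3 percentage points)

- amounts and yields of target count solid product too
- given per volume of solution although it is solid: solid substrate, solid product
- steps thought possible: target <-> isomer of the product; solid substrate <-> dissolved substrate; solid product <-> target; solid substrate + protic impurity -> quenched substrate; dissolved substrate + reagent -> target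
- at the start none of the solid substrate is in solution

* the best time, 2.5 d at the latest, for target
* the amount of target, in percent of the solid substrate charged, at that time

What does one target cost? One reagent, by the step from dissolved substrate, so in the green run the charge minus the target read is an upper figure for the reagent left.

Does that figure decay cleanly? At 2.50 d the natural logarithm of charge over charge minus target comes to 0.921; call it the reagent exponent. It climbs by 0.434 d⁻¹ up to 1.25 d and 0.398 d⁻¹ afterwards, so I read the reagent as roughly pseudo-first-order.

What does the new charge give? With the same exponent at the same time, the flask's reagent turnover is 63.2% of the solid substrate charged.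

Where is that weak? The exponent sees target, not what target became. The green run lacks 43.7% at its end; quench can take 10.0%, and the remaining 33.7%, if quench took that much, is dissolved substrate or isomer of the product, which these readings do not divide. So my figure is 63.2% less a correction I cannot size. The green target still gained 3.6 percentage points in its last interval, more than the scatter, so for the flask I take the latest time, a judgement carried over from the green run.

The forecast, which puts a size on the correction where I did not, gives 52% at 2.5 d, less than my uncorrected figure, in its words “Target is probably still rising, or near its peak”.

The flask gives 51.7% at 2.50 d.

    target ⇌ isomer of the product (K = 2.80, k = 0.00720 h⁻¹)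
    solid substrate ⇌ dissolved substrate, rate k2*(cs2 - [dissolved substrate]) while solid is left; crystals form when [dissolved substrate] > cs2 (solubility = 0.640 M, k = 0.0460 h⁻¹)
    solid product ⇌ target, rate k3*(cs3 - [target]) while solid is left; crystals form when [target] > cs3 (solubility = 0.730 M, k = 1.90 h⁻¹)
    solid substrate + protic impurity → quenched substrate (k = 0.110 L mol⁻¹ h⁻¹)
    dissolved substrate + reagent → target (k = 0.0770 L mol⁻¹ h⁻¹)

At the end of this flask, the reagent's half-life by coupling is 1.3 d, shorter than the 4.0 d forward half-life of dissolved target going to isomer of the product. The reagent used there is 62.8% of the solid substrate charged, against the 63.2% from the exponent, and isomer of the product holds 11.0%. In the neighbour flask with 0.260 equiv of reagent, read at 2.50 d, the exponent gives 15.6%, the reagent used is 20.7%, and target holds 16.9%.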